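## Analysis of the target

The target is a spiro-tricycle. A 1,2,3-trimethoxybenzene (ring A, carbons Ca–Cf; Ca and Cf are the fusion carbons, Cb carries H, and Cc, Cd and Ce carry the methoxy groups) is fused to a seven-membered carbocycle (ring B: Cs, C9H2, C8H(CH3), C7H(CH3), C6H(OBz), Ca, Cf), and the benzylic quaternary carbon Cs on Cf is also the sp3 carbon of a 2,6-dimethoxycyclohexa-2,5-dienone (ring C: Cs–C2'H=C3'(OCH3)–C4'(=O)–C5'(OCH3)=C6'H). There are three contiguous stereocentres, C6 (R), C7 (S) and C8 (R): the C7 methyl group is trans to both the C6 benzoate and the C8 methyl group, so the benzoate and the C8 methyl group are cis. Cs carries two constitutionally identical arms and is not a stereocentre, but it becomes one in every intermediate whose ring C is not yet symmetrical. The sensitive groups are the cross-conjugated dienone (open to a dienone–phenol rearrangement in acid, because an electron-rich aryl group sits on its sp3 carbon), its two enol ethers, and the benzylic benzoate on a para-methoxy-substituted arene, which can ionise, eliminate towards C7 or be saponified. The difficulties are the quaternary carbon Cs between an ortho-substituted arene and two rings, the all-trans triad C6–C8 on a flexible seven-membered ring, and the need to tell two ketones apart once ring B has been closed through a C6 carbonyl. The strategy rests on the segment Cs–C2'H=C3'(OCH3)–C4'(=O)–C5'–C6' of ring C: it is the retron of a Robinson annulation in which Cs is the α-carbon and C2' the formyl carbon of an α-aryl aldehyde, while C3', C4', C5' and C6' are the four carbons of a vinyl ketone that already carries the C3' methoxy group. C7 and C8 lie outside that reacting system, so they can be brought in as a C2-symmetric four-carbon unit, and C6 can be set last by reduction and inversion.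

## Retrosynthetic reasoning

**Ring C end game (23 ⇒ 22 ⇒ 20 ⇒ 19).** The O–CH3 bond at C5' is cut first, then the oxidation level at C5' is lowered, then the C5'–O bond is removed. The dienone must not meet acid, so ring C is kept as a mono-enone until all acid chemistry is over. In enone 19 only C5' carries enolisable hydrogen (C2' is vinylic, Cs quaternary), so the second oxygen can be placed regiospecifically. Oxidation of 20 gives diketone 21, which can enolise only towards C6' and so gives diosphenol 22. O-Methylation then makes ring C symmetrical, Cs stops being stereogenic, and all epimer pairs carried up to that point converge on 23.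

**C6 ester (19 ⇒ 18).** The C6–O bond is cut with inversion. A hindered hydride should reach the C6 ketone from the face away from the C7 methyl group and give the 6,7-cis alcohol 18, so the trans benzoate is best made by SN2 displacement at C6 with the carboxylate as nucleophile. Ester and correct configuration then arrive in one operation.

**C6 carbinol (18 ⇒ 16, through 17).** The C6–H bond is cut. Dione 16 has two ketones, and the ring C enone carbonyl is the more electrophilic one. The forward step therefore first converts ring C into its cross-conjugated lithium dienolate 17 by kinetic deprotonation at the unhindered C5' methylene; the tertiary C7–H is the only competing acidic site. The C6 aryl ketone is then reduced, and protonation on work-up returns the enone.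

**Ring B (16 ⇒ 14, through 15).** The Ca–C6 bond is cut. Ca is the only C–H position of ring A ortho to Cs, it is para to the Cd methoxy group, and a C6 acylium ion can reach only this carbon in a ring of reasonable size. Cutting here leaves acid 14 with a linear, stereodefined chain. Cutting C6–C7 or C7–C8 instead would break into the stereotriad, and cutting Cf–Cs would require arylation of a quaternary carbon. The forward reaction is an intramolecular Friedel–Crafts acylation that must spare the ring C enol ether and the C7 centre.

**Functional-group changes (14 ⇒ 13 ⇒ 12).** The C6 carboxyl group is traced back to a silyl-protected primary alcohol, which is inert to enolates, hydride and enamine chemistry and so can be carried through the construction of ring C.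

**Ring C (12 ⇒ 8 + 9, through 10 and 11).** The Cs–C6' and C2'=C3' bonds are cut. This is the only disconnection of ring C that creates the quaternary carbon from an sp3 C–H bond already activated by both the aryl and the formyl group, and it delivers C3' with its methoxy group in place. The forward reaction must add the α-carbon of aldehyde 8 to the vinyl terminus of 9 and then close the ring by aldol condensation through the methoxymethyl carbon. The new stereocentre at Cs needs no control.

**Chain attachment (8 ⇒ 7 ⇒ 6 + 4).** The Cs–C9 bond is cut. The break falls at a methylene between the benzylic carbon and C8, so no stereocentre is formed next to C8, and the electron-rich arene part is separated from the stereodefined chain. The forward reaction is alkylation of the enolate of ester 6 with the β-branched primary iodide 4, followed by partial reduction of the ester to aldehyde 8.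

**Building blocks (4 ⇒ 3 ⇒ 2 ⇒ 1; 6 ⇒ 5).** Iodide 4 goes back through alcohol 3 and diol 2 to acid 1. The C2 axis of 1 makes its two ends equivalent, so monoprotection of 2 needs no selectivity, and the trans relationship of the C7 and C8 methyl groups is bought, not made. Ester 6 comes from acid 5.

## Alternatives that were turned down

**Alternative 1:** Both C–CH3 bonds of ring B are disconnected. The precursor is the achiral benzocycloheptadienone A1 (C6 ketone conjugated with a C7=C8 double bond, two methyl ester groups on the future Cs). In the forward sense a methyl group would be transferred from a methylzinc reagent to C8 under copper catalysis with a chiral phosphoramidite, and the zinc enolate would be trapped at C7 by a methyl halide from the face opposite the new C8 substituent, giving the trans-dimethyl ketone A2.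
- For it: both methyl-bearing centres come from catalysis on an achiral substrate, no chiral building block is needed, and the C6 carbonyl is in place. A2 holds no second ketone, so the C6 reduction that is delicate in the chosen route would be straightforward; on that point this alternative is stronger.
- Against it: A1 is an aryl vinyl ketone in a seven-membered ring, where enantioselective methyl transfer is less secure than for simple cycloalkenones. Zinc enolates react sluggishly with alkyl halides, so the second C–C bond tends to need additives and may lose the trans relationship through proton exchange. Ring C would still have to be grown on a malonate carbon by two reductions, a double condensation and several oxidation-level changes, around a carbon prone to retro-Claisen cleavage.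
- Comparison: the chosen route takes C7 and C8 with a secured trans relationship from acid 1 and makes ring C with its C3' oxygen in one step from 8 and 9. It gives up the catalytic origin of chirality and accepts the masking manoeuvre of step 11.

**Alternative 2:** C6–C7 and C8–C9 are disconnected. Ring B is seen as spiro-indanone A3 (five-membered ketone made of C6, C9, Cs, Cf and Ca; ring C as a ketal-protected cyclohexanone) plus but-2-yne A4. In the forward sense rhodium catalysis, with a carbene ligand and an aminopyridine co-catalyst acting as a transient directing group, would insert the metal into the C6–C9 bond; the alkyne would insert into the rhodacycle and reductive elimination would give the ring-expanded enone A5 with a tetrasubstituted C7=C8 bond.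
- For it: two skeletal bonds and every carbon of ring B, both methyl groups included, are installed in one atom-economic step. The spiro centre is made on a symmetrical ring, so no epimer mixtures arise. In bond-forming economy for ring B it is superior to the chosen route, which needs five steps from 12 to 16.
- Against it: A5 has no stereocentre. C7 and C8 would have to come from enantioselective reduction of a tetrasubstituted alkene conjugated to an aryl ketone, and syn delivery of hydrogen gives the cis-dimethyl compound, so C7 would then have to be epimerised. The C–C activation must tolerate a quaternary carbon and a methoxy-rich arene next to the reacting bond. Ring C arrives as a plain ketal and would need deprotection, twofold α-oxygenation and methylation, and twofold dehydrogenation.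
- Comparison: the chosen route secures the absolute and relative configuration from 1 and the ring C oxygenation from 9, at the price of a longer linear approach to ring B.

**Alternative 3:** C6–C7 is disconnected. The precursor is the achiral aryl aldehyde A6 (formyl group on Ca; a malonate carbon as future Cs carrying a 2-methylbut-2-enyl chain). In the forward sense a chiral Lewis acid of the scandium–pybox type, or a confined chiral Brønsted acid, would activate the aldehyde; C7 of the trisubstituted alkene would attack C6 while a hydrogen of the C8 methyl group passes to oxygen (type 2 carbonyl-ene reaction), closing ring B to the 6,7-cis homoallylic alcohol A7 with an exocyclic methylene group at C8.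
- For it: ring closure, C6 and C7 come in one catalytic step from an achiral precursor. C6 is formed directly at the alcohol level, so no ketone has to be reduced beside another carbonyl; here it is stronger than the chosen route at that route's weakest point. The C6 hydroxyl group could also direct hydrogenation of the methylene group to set C8.
- Against it: seven-membered carbonyl-ene closures are far less favourable than six-membered ones. The aldehyde is deactivated by the para Cd methoxy group, while the product is a benzylic alcohol that can ionise under the same acid. Enantio- and diastereocontrol would rest on a single untested catalyst–substrate match. The 6,7-cis product still needs inversion at C6, and ring C must again be built from a malonate.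
- Comparison: the chosen route uses a well-understood reaction for each stereocentre and has the ring C solution built into its key step; it pays with the extra care needed in step 11.

Key step: step 7

## Route

Assumption: acid 1 is taken as purchasable in enantiopure form; if only the stereoisomer mixture is at hand, the chiral diastereomer is separated from the meso acid and resolved as a salt with an enantiopure amine before step 1.

Remark: from 12 to 22 every compound is a pair of epimers at Cs (20 also at C5'). They are carried on together because both converge on the single target once ring C is symmetrical. Spiro compounds are named with the atom labels defined in the analysis.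

Step 1
Reactants: 1 (2S,3S)-2,3-dimethylbutanedioic acid
Product: 2 (2S,3S)-2,3-dimethylbutane-1,4-diol
Conditions: LiAlH4, THF, 0 °C → reflux; aq. NaOH work-up
Reagents that add atoms: none
Why: Hydride reduction of both carboxyl groups; the carboxylate α-positions are not enolised under these conditions, so the C2-symmetric trans arrangement of the two methyl groups (the future C7 and C8) should be carried over unchanged.

Step 2
Reactants: 2 (2S,3S)-2,3-dimethylbutane-1,4-diol
Product: 3 (2S,3S)-4-{[tert-butyl(diphenyl)silyl]oxy}-2,3-dimethylbutan-1-ol
Conditions: NaH (1.0 equiv), THF, rt; then t-BuPh2SiCl (1.0 equiv), rt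
Reagents that add atoms: tert-butyl(chloro)diphenylsilane, CC(C)(C)[Si](Cl)(c1ccccc1)c1ccccc1
Why: Monosilylation of a symmetrical diol through its sparingly soluble monosodium alkoxide; the two hydroxyl groups are homotopic (C2 axis), so either gives the same product. The diphenylsilyl ether is chosen because it must later survive a warm acetate buffer.

Step 3
Reactants: 3 (2S,3S)-4-{[tert-butyl(diphenyl)silyl]oxy}-2,3-dimethylbutan-1-ol
Product: 4 tert-butyl{[(2S,3S)-4-iodo-2,3-dimethylbutyl]oxy}diphenylsilane
Conditions: I2, PPh3, imidazole, CH2Cl2, 0 °C → rt
Reagents that add atoms: iodine, II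
Why: Appel-type iodination through the alkoxyphosphonium salt; substitution occurs at the primary carbon only, so neither stereocentre is touched.

Step 4
Reactants: 5 (2,3,4-trimethoxyphenyl)acetic acid
Product: 6 methyl (2,3,4-trimethoxyphenyl)acetate
Conditions: MeOH, H2SO4 (cat.), reflux
Reagents that add atoms: methanol, CO
Why: Fischer esterification; it gives an enolisable ester for C-alkylation and for later partial reduction.

Step 5
Reactants: 6 methyl (2,3,4-trimethoxyphenyl)acetate and 4 tert-butyl{[(2S,3S)-4-iodo-2,3-dimethylbutyl]oxy}diphenylsilane
Product: 7 methyl (4R,5S)-6-{[tert-butyl(diphenyl)silyl]oxy}-4,5-dimethyl-2-(2,3,4-trimethoxyphenyl)hexanoate (both epimers at C2)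
Conditions: LiN(i-Pr)2, THF, −78 °C; then 4, DMPU, −78 °C → rt
Reagents that add atoms: none
Why: Alkylation of a benzylic ester enolate with a primary iodide forms the Cs–C9 bond; the weakly basic aryl-stabilised enolate and the polar cosolvent should favour SN2 over elimination at the β-branched iodide. The new centre at C2 is formed without control and is erased in step 7.

Step 6
Reactants: 7 methyl (4R,5S)-6-{[tert-butyl(diphenyl)silyl]oxy}-4,5-dimethyl-2-(2,3,4-trimethoxyphenyl)hexanoate
Product: 8 (4R,5S)-6-{[tert-butyl(diphenyl)silyl]oxy}-4,5-dimethyl-2-(2,3,4-trimethoxyphenyl)hexanal (both epimers at C2)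
Conditions: i-Bu2AlH (1.1 equiv), CH2Cl2, −78 °C; MeOH quench, aq. KNaC4H4O6
Reagents that add atoms: none
Why: Partial reduction of an ester; the tetrahedral aluminium hemiacetal of the α-branched ester persists at −78 °C and releases the aldehyde only on work-up. The aldehyde is used at once because α-aryl aldehydes oxidise easily in air.

Step 7
Reactants: 8 (4R,5S)-6-{[tert-butyl(diphenyl)silyl]oxy}-4,5-dimethyl-2-(2,3,4-trimethoxyphenyl)hexanal and 9 1-methoxybut-3-en-2-one
Product: 12 4-[(2R,3S)-4-{[tert-butyl(diphenyl)silyl]oxy}-2,3-dimethylbutyl]-2-methoxy-4-(2,3,4-trimethoxyphenyl)cyclohex-2-en-1-one (both epimers at C4 = Cs), via pyrrolidine enamine 10 (not isolated), via keto aldehyde 11 (not isolated)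
Conditions: pyrrolidine, 4 Å MS, PhMe, rt → 50 °C, then evaporation; 9, MeCN, 0 °C → rt; then AcOH, NaOAc, H2O, 60 °C
Reagents that add atoms: none
Why: Condensation of 8 with pyrrolidine gives the aryl-conjugated enamine 10, whose nucleophilic carbon is the future Cs; it adds in a conjugate sense to the unsubstituted terminus of 9 (Stork enamine Michael addition), forming the Cs–C6' bond and the quaternary carbon. The aqueous acetate buffer hydrolyses the adduct to keto aldehyde 11, whose formyl group has no α-hydrogen and can therefore act only as the acceptor. Pyrrolidinium acetate then promotes the intramolecular aldol condensation: of the two α-carbons of the ketone only the methoxymethyl carbon C3' can reach C2' through a six-membered transition state (the other would close a cyclobutane), so C2'–C3' forms by a 6-(enolendo)-exo-trig closure and E1cB dehydration gives the enol ether double bond C2'=C3' directly. The closest known reaction type is the Robinson annulation of α-aryl α-alkyl aldehydes with but-3-en-2-one to 4-alkyl-4-arylcyclohex-2-enones, and alkoxymethyl vinyl ketones are established annulation partners that give 2-alkoxycyclohex-2-enones. The only new stereocentre is Cs, formed without control on either face of the enamine; both epimers are carried on because Cs stops being stereogenic once ring C is symmetrical, and C7 and C8 lie outside the reacting system. The step needs 1,4- over 1,2-addition and C- over N-alkylation, which the soft enamine carbon and the unhindered vinyl terminus should secure, and aldol regiochemistry, which ring size secures. The neutral Michael stage avoids base-induced polymerisation of 9, and the t-BuPh2Si ether should survive the buffer.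

Step 8
Reactants: 12 4-[(2R,3S)-4-{[tert-butyl(diphenyl)silyl]oxy}-2,3-dimethylbutyl]-2-methoxy-4-(2,3,4-trimethoxyphenyl)cyclohex-2-en-1-one
Product: 13 4-[(2R,3S)-4-hydroxy-2,3-dimethylbutyl]-2-methoxy-4-(2,3,4-trimethoxyphenyl)cyclohex-2-en-1-one (both epimers at C4)
Conditions: Bu4NF, THF, 0 °C → rt
Reagents that add atoms: none
Why: Fluoride cleavage of the silyl ether; the enone, the enol ether and the aryl ethers are inert to fluoride, and the hydroxyl group is too remote from the hindered β-carbon C2' for conjugate addition.

Step 9
Reactants: 13 4-[(2R,3S)-4-hydroxy-2,3-dimethylbutyl]-2-methoxy-4-(2,3,4-trimethoxyphenyl)cyclohex-2-en-1-one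
Product: 14 (2S,3R)-4-[3-methoxy-4-oxo-1-(2,3,4-trimethoxyphenyl)cyclohex-2-en-1-yl]-2,3-dimethylbutanoic acid (both epimers at ring C1 = Cs)
Conditions: TEMPO (cat.), PhI(OAc)2 (2.2 equiv), MeCN/H2O 1:1, rt
Reagents that add atoms: water, O
Why: Oxoammonium-mediated oxidation of the primary alcohol to the aldehyde and, through its hydrate, to the acid; the near-neutral conditions should leave the enol ether, the electron-rich arene and the C7 stereocentre (α to the transient aldehyde) intact.

Step 10
Reactants: 14 (2S,3R)-4-[3-methoxy-4-oxo-1-(2,3,4-trimethoxyphenyl)cyclohex-2-en-1-yl]-2,3-dimethylbutanoic acid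
Product: 16 (7S,8R)-spiro dione: ring B 7,8-dimethyl C6 ketone fused to ring A and spiro-linked at Cs to ring C 3'-methoxycyclohex-2'-en-4'-one (both Cs epimers), via acid chloride 15 (not isolated)
Conditions: (COCl)2, DMF (cat.), CH2Cl2, 0 °C → rt, evaporation; then SnCl4, CH2Cl2 (high dilution), −40 → 0 °C
Reagents that add atoms: none
Why: Intramolecular Friedel–Crafts acylation closes ring B by forming Ca–C6. Ca is the only C–H ortho to Cs, it is para to the Cd methoxy group, and the quaternary Cs favours cyclisation (Thorpe–Ingold effect). The ring C enone is deactivated by complexation with the Lewis acid, and without base no ketene can form from 15, so C7 should keep its configuration.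

Step 11
Reactants: 16 (7S,8R)-spiro dione
Product: 18 (6S,7S,8R)-6-hydroxy spiro enone: C6 carbinol cis to the C7 methyl group; ring C 3'-methoxycyclohex-2'-en-4'-one (both Cs epimers), via lithium dienolate 17 (not isolated)
Conditions: LiN(SiMe3)2 (1.05 equiv), THF, −78 °C; then LiBH(s-Bu)3, −78 → −40 °C; aq. NH4Cl
Reagents that add atoms: none
Why: Kinetic deprotonation by the hindered amide should occur at the unhindered C5' methylene of ring C and not at the tertiary C7–H, giving the cross-conjugated dienolate 17, whose carbonyl is inert to hydride (masking of an enone as its enolate during reduction of a second ketone). The bulky borohydride should then attack the C6 aryl ketone from the face away from the C7 methyl group, as with 2-alkyl benzocycloalkanones, giving the 6,7-cis (6S) alcohol. Protonation of 17 at C5' on work-up returns the enone.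

Step 12
Reactants: 18 (6S,7S,8R)-6-hydroxy spiro enone
Product: 19 (6R,7S,8R)-6-benzoyloxy spiro enone: benzoate trans to the C7 methyl group; ring C 3'-methoxycyclohex-2'-en-4'-one (both Cs epimers)
Conditions: PhCO2H, PPh3, diisopropyl azodicarboxylate, PhMe, 0 °C → rt
Reagents that add atoms: benzoic acid, OC(=O)c1ccccc1
Why: Mitsunobu esterification; the benzoate displaces the alkoxyphosphonium group at C6 with inversion, turning the 6S carbinol into the 6R ester and completing the all-trans triad. The non-polar solvent and low temperature are chosen to disfavour ionisation of the benzylic position.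

Step 13
Reactants: 19 (6R,7S,8R)-6-benzoyloxy spiro enone
Product: 20 (6R,7S,8R)-6-benzoyloxy-5'-hydroxy spiro enone: ring C 5'-hydroxy-3'-methoxycyclohex-2'-en-4'-one (epimers at Cs and C5')
Conditions: KN(SiMe3)2, THF, −78 °C; then 3-phenyl-2-(phenylsulfonyl)oxaziridine, −78 °C; aq. NH4Cl
Reagents that add atoms: 3-phenyl-2-(phenylsulfonyl)oxaziridine, O=S(=O)(N1OC1c1ccccc1)c1ccccc1
Why: Enolate hydroxylation with an N-sulfonyloxaziridine; 19 has enolisable hydrogen only at C5', so the potassium dienolate forms regiospecifically and is oxygenated there, while the non-enolisable benzoate is not attacked at −78 °C. The configuration of the new C5' centre is irrelevant because it is oxidised in step 14.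

Step 14
Reactants: 20 (6R,7S,8R)-6-benzoyloxy-5'-hydroxy spiro enone
Product: 22 (6R,7S,8R)-6-benzoyloxy spiro diosphenol: ring C 5'-hydroxy-3'-methoxycyclohexa-2',5'-dien-4'-one (both Cs epimers), via 1,2-diketone 21 (not isolated)
Conditions: (COCl)2, DMSO, CH2Cl2, −78 °C; then Et3N, −78 → 0 °C
Reagents that add atoms: none
Why: Swern oxidation of the α-hydroxy ketone gives 1,2-diketone 21, which can enolise only towards C6' and should do so under the amine base, giving the cross-conjugated diosphenol 22; aromatisation is blocked by the quaternary Cs.

Step 15
Reactants: 22 (6R,7S,8R)-6-benzoyloxy spiro diosphenol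
Product: 23 CNP0201356.1: (6R,7S,8R)-6-benzoyloxy-7,8-dimethyl spiro compound with ring C 3',5'-dimethoxycyclohexa-2',5'-dien-4'-one
Conditions: Me2SO4, K2CO3, acetone, rt → 40 °C
Reagents that add atoms: dimethyl sulfate, COS(=O)(=O)OC
Why: O-Methylation of the acidic diosphenol; the hard electrophile and the position of C6' next to the quaternary Cs favour O- over C-alkylation, and the benzoate is inert to K2CO3 in acetone. With both arms of ring C now identical, Cs is no longer stereogenic and the epimer pair collapses to the single target.

## Compound list

1 | (2S,3S)-2,3-dimethylbutanedioic acid ((2S,3S)-2,3-dimethylsuccinic acid) | OC(=O)[C@@H](C)[C@H](C)C(=O)O | starting material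
2 | (2S,3S)-2,3-dimethylbutane-1,4-diol | OC[C@@H](C)[C@H](C)CO | intermediate
3 | (2S,3S)-4-{[tert-butyl(diphenyl)silyl]oxy}-2,3-dimethylbutan-1-ol | OC[C@@H](C)[C@H](C)CO[Si](c1ccccc1)(c1ccccc1)C(C)(C)C | intermediate
4 | tert-butyl{[(2S,3S)-4-iodo-2,3-dimethylbutyl]oxy}diphenylsilane | IC[C@@H](C)[C@H](C)CO[Si](c1ccccc1)(c1ccccc1)C(C)(C)C | intermediate
5 | (2,3,4-trimethoxyphenyl)acetic acid | COc1ccc(CC(=O)O)c(OC)c1OC | starting material
6 | methyl (2,3,4-trimethoxyphenyl)acetate | COC(=O)Cc1ccc(OC)c(OC)c1OC | intermediate
7 | methyl (4R,5S)-6-{[tert-butyl(diphenyl)silyl]oxy}-4,5-dimethyl-2-(2,3,4-trimethoxyphenyl)hexanoate, both epimers at C2 | COC(=O)C(C[C@@H](C)[C@H](C)CO[Si](c1ccccc1)(c1ccccc1)C(C)(C)C)c1ccc(OC)c(OC)c1OC | intermediate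
8 | (4R,5S)-6-{[tert-butyl(diphenyl)silyl]oxy}-4,5-dimethyl-2-(2,3,4-trimethoxyphenyl)hexanal, both epimers at C2 | O=CC(C[C@@H](C)[C@H](C)CO[Si](c1ccccc1)(c1ccccc1)C(C)(C)C)c1ccc(OC)c(OC)c1OC | intermediate
9 | 1-methoxybut-3-en-2-one | COCC(=O)C=C | starting material
10 | pyrrolidine enamine of 8: 1-[(4R,5S)-6-{[tert-butyl(diphenyl)silyl]oxy}-4,5-dimethyl-2-(2,3,4-trimethoxyphenyl)hex-1-en-1-yl]pyrrolidine | C1CCN(C1)C=C(C[C@@H](C)[C@H](C)CO[Si](c1ccccc1)(c1ccccc1)C(C)(C)C)c1ccc(OC)c(OC)c1OC | intermediate (not isolated)
11 | keto aldehyde: 2-[(2R,3S)-4-{[tert-butyl(diphenyl)silyl]oxy}-2,3-dimethylbutyl]-6-methoxy-5-oxo-2-(2,3,4-trimethoxyphenyl)hexanal, both epimers at C2 | O=CC(CCC(=O)COC)(C[C@@H](C)[C@H](C)CO[Si](c1ccccc1)(c1ccccc1)C(C)(C)C)c1ccc(OC)c(OC)c1OC | intermediate (not isolated)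
12 | 4-[(2R,3S)-4-{[tert-butyl(diphenyl)silyl]oxy}-2,3-dimethylbutyl]-2-methoxy-4-(2,3,4-trimethoxyphenyl)cyclohex-2-en-1-one, both epimers at C4 (Cs) | COC1=CC(CCC1=O)(C[C@@H](C)[C@H](C)CO[Si](c1ccccc1)(c1ccccc1)C(C)(C)C)c1ccc(OC)c(OC)c1OC | intermediate
13 | 4-[(2R,3S)-4-hydroxy-2,3-dimethylbutyl]-2-methoxy-4-(2,3,4-trimethoxyphenyl)cyclohex-2-en-1-one, both epimers at C4 | COC1=CC(CCC1=O)(C[C@@H](C)[C@H](C)CO)c1ccc(OC)c(OC)c1OC | intermediate
14 | (2S,3R)-4-[3-methoxy-4-oxo-1-(2,3,4-trimethoxyphenyl)cyclohex-2-en-1-yl]-2,3-dimethylbutanoic acid, both epimers at Cs | COC1=CC(CCC1=O)(C[C@@H](C)[C@H](C)C(=O)O)c1ccc(OC)c(OC)c1OC | intermediate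
15 | acid chloride of 14: (2S,3R)-4-[3-methoxy-4-oxo-1-(2,3,4-trimethoxyphenyl)cyclohex-2-en-1-yl]-2,3-dimethylbutanoyl chloride | COC1=CC(CCC1=O)(C[C@@H](C)[C@H](C)C(=O)Cl)c1ccc(OC)c(OC)c1OC | intermediate (not isolated)
16 | (7S,8R)-spiro dione: ring B with C6 ketone and 7,8-dimethyl groups, fused to trimethoxy ring A; ring C 3'-methoxycyclohex-2'-en-4'-one; both Cs epimers | COC1=CC2(CCC1=O)C[C@@H](C)[C@H](C)C(=O)c1cc(OC)c(OC)c(OC)c12 | intermediate
17 | lithium dienolate of 16 (ring C C4'-enolate with C4'=C5' and C2'=C3' double bonds; C6 ketone free) | [Li+].COC1=CC2(CC=C1[O-])C[C@@H](C)[C@H](C)C(=O)c1cc(OC)c(OC)c(OC)c12 | intermediate (not isolated)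
18 | (6S,7S,8R)-6-hydroxy spiro enone (C6–OH cis to C7–CH3); both Cs epimers | COC1=CC2(CCC1=O)C[C@@H](C)[C@H](C)[C@H](O)c1cc(OC)c(OC)c(OC)c12 | intermediate
19 | (6R,7S,8R)-6-benzoyloxy spiro enone (benzoate trans to C7–CH3); both Cs epimers | COC1=CC2(CCC1=O)C[C@@H](C)[C@H](C)[C@@H](OC(=O)c1ccccc1)c1cc(OC)c(OC)c(OC)c12 | intermediate
20 | (6R,7S,8R)-6-benzoyloxy-5'-hydroxy spiro enone; epimers at Cs and C5' | COC1=CC2(CC(O)C1=O)C[C@@H](C)[C@H](C)[C@@H](OC(=O)c1ccccc1)c1cc(OC)c(OC)c(OC)c12 | intermediate
21 | (6R,7S,8R)-6-benzoyloxy spiro 4',5'-diketone (ring C 3'-methoxycyclohex-2'-ene-4',5'-dione) | COC1=CC2(CC(=O)C1=O)C[C@@H](C)[C@H](C)[C@@H](OC(=O)c1ccccc1)c1cc(OC)c(OC)c(OC)c12 | intermediate (not isolated)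
22 | (6R,7S,8R)-6-benzoyloxy spiro diosphenol (ring C 5'-hydroxy-3'-methoxycyclohexa-2',5'-dien-4'-one); both Cs epimers | COC1=CC2(C=C(O)C1=O)C[C@@H](C)[C@H](C)[C@@H](OC(=O)c1ccccc1)c1cc(OC)c(OC)c(OC)c12 | intermediate
23 | CNP0201356.1: (6R,7S,8R)-6-benzoyloxy-7,8-dimethyl spiro compound, ring A 1,2,3-trimethoxybenzene, ring C 3',5'-dimethoxycyclohexa-2',5'-dien-4'-one | COC1=CC2(C=C(OC)C1=O)C[C@@H](C)[C@H](C)[C@@H](OC(=O)c1ccccc1)c1cc(OC)c(OC)c(OC)c12 | target

## Step count and least certain steps

Total step count: 15. Longest linear sequence: 14 steps (steps 1–3 and 5–15, from acid 1).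

**Step 7 (key step).** The Michael addition at the crowded enamine carbon (ortho-methoxyaryl group, β-branched chain) may be slow enough that 9 polymerises or is consumed by amine addition, and the aldol condensation may stop before dehydration. Fallback, from 8 back to 12: the annulation is run with but-3-en-2-one under the same enamine protocol to give the methoxy-free enone F1, 4-[(2R,3S)-4-{[tert-butyl(diphenyl)silyl]oxy}-2,3-dimethylbutyl]-4-(2,3,4-trimethoxyphenyl)cyclohex-2-en-1-one. Weitz–Scheffer epoxidation (H2O2, NaOH, MeOH, 0 °C) gives the 2,3-epoxy ketone F2. NaOMe in MeOH then opens the epoxide at the carbonyl-activated carbon C3', and the resulting β-hydroxy ketone loses water to give the 2-methoxy enone 12. The methoxy group is thus introduced after ring formation and not with the vinyl ketone.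

**Step 11.** Enolisation may be incomplete or not site-selective. Any ring C carbonyl left unmasked would be reduced before the C6 ketone, and deprotonation at C7, or proton exchange between 17 and unreacted ketone during a slow reduction, would epimerise C7. The two Cs epimers may also differ in facial selectivity. Fallback, from 16 back to 19, masks ring C covalently without base. Luche reduction (NaBH4, CeCl3·7H2O, MeOH/CH2Cl2, −78 °C) reduces the more electrophilic ring C carbonyl and gives the allylic alcohol F3 with the C6 ketone intact. Silylation (t-BuMe2SiCl, imidazole, DMF) gives the silyl ether F4. LiBH(s-Bu)3 at −78 °C gives the 6S alcohol F5, and Mitsunobu esterification as in step 12 gives the 6R benzoate F6. Bu4NF buffered with AcOH frees the allylic alcohol F7, and Dess–Martin periodinane with NaHCO3 re-forms the enone 19.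

**Step 12.** The activated benzylic oxyphosphonium intermediate may ionise to a para-methoxy-stabilised cation, leading to loss of stereospecificity or elimination towards C7, and SN2 displacement beside a methyl-bearing carbon may be slow. Fallback, from 16 back to 20, sets the 6R configuration by reagent control and esterifies with retention. Kinetic enolisation as in step 11 with trapping by Et3SiCl gives the triethylsilyl dienol ether F8. Corey–Bakshi–Shibata reduction with (S)-2-methyl-CBS-oxazaborolidine and BH3·SMe2 (aryl as the large group) should give the 6R alcohol F9. BzCl, DMAP and pyridine give the benzoate F10. Rubottom oxidation of the silyl enol ether (dimethyldioxirane, acetone, −40 °C; then aqueous citric acid) gives the α'-hydroxy enone 20, bypassing steps 11–13.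

**Step 10.** Ca is only moderately activated (para to the twisted Cd methoxy group, meta to the other two), so the acylium ion may instead attack the enol ether carbon C2' of ring C (a six-membered closure), the Lewis acid may cleave that enol ether, or intermolecular acylation at Cb may compete. Fallback, from 8 back to 16, keeps the enol ether out of the acid step. The methoxy-free enone F1 of the key-step fallback is desilylated (Bu4NF) to the alcohol F11 and oxidised (TEMPO, PhI(OAc)2) to the acid F12. Cyclisation through the acid chloride with SnCl4, or with P2O5 in MeSO3H, gives the dione F13. Epoxidation (H2O2, NaOH, MeOH) gives the epoxy ketone F14, and NaOMe in MeOH gives 16. Any epimerisation at C7 during the two basic steps should favour the wanted trans-dimethyl arrangement.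

## Further compounds

F1 | step 7 | 4-[(2R,3S)-4-{[tert-butyl(diphenyl)silyl]oxy}-2,3-dimethylbutyl]-4-(2,3,4-trimethoxyphenyl)cyclohex-2-en-1-one, both epimers at C4 | O=C1C=CC(CC1)(C[C@@H](C)[C@H](C)CO[Si](c1ccccc1)(c1ccccc1)C(C)(C)C)c1ccc(OC)c(OC)c1OC
F2 | step 7 | 2,3-epoxide of F1: 4-[(2R,3S)-4-{[tert-butyl(diphenyl)silyl]oxy}-2,3-dimethylbutyl]-2,3-epoxy-4-(2,3,4-trimethoxyphenyl)cyclohexan-1-one, mixture of diastereomers | O=C1CCC(C[C@@H](C)[C@H](C)CO[Si](c3ccccc3)(c3ccccc3)C(C)(C)C)(c3ccc(OC)c(OC)c3OC)C2OC12
F3 | step 11 | (7S,8R)-spiro hydroxy ketone: ring C 3'-methoxycyclohex-2'-en-4'-ol, C6 ketone, mixture of diastereomers | COC1=CC2(CCC1O)C[C@@H](C)[C@H](C)C(=O)c1cc(OC)c(OC)c(OC)c12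
F4 | step 11 | tert-butyldimethylsilyl ether of F3 | COC1=CC2(CCC1O[Si](C)(C)C(C)(C)C)C[C@@H](C)[C@H](C)C(=O)c1cc(OC)c(OC)c(OC)c12
F5 | step 11 | (6S,7S,8R)-6-hydroxy compound from F4 (C6–OH cis to C7–CH3) | COC1=CC2(CCC1O[Si](C)(C)C(C)(C)C)C[C@@H](C)[C@H](C)[C@H](O)c1cc(OC)c(OC)c(OC)c12
F6 | step 11 | (6R,7S,8R)-6-benzoate from F5 | COC1=CC2(CCC1O[Si](C)(C)C(C)(C)C)C[C@@H](C)[C@H](C)[C@@H](OC(=O)c1ccccc1)c1cc(OC)c(OC)c(OC)c12
F7 | step 11 | (6R,7S,8R)-6-benzoyloxy spiro allylic alcohol (ring C 3'-methoxycyclohex-2'-en-4'-ol) | COC1=CC2(CCC1O)C[C@@H](C)[C@H](C)[C@@H](OC(=O)c1ccccc1)c1cc(OC)c(OC)c(OC)c12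
F8 | step 12 | triethylsilyl dienol ether of 16 (ring C 3'-methoxy-4'-triethylsilyloxycyclohexa-2',4'-diene; C6 ketone) | CC[Si](CC)(CC)OC1=CCC2(C=C1OC)C[C@@H](C)[C@H](C)C(=O)c1cc(OC)c(OC)c(OC)c12
F9 | step 12 | (6R,7S,8R)-6-hydroxy silyl dienol ether (C6–OH trans to C7–CH3) | CC[Si](CC)(CC)OC1=CCC2(C=C1OC)C[C@@H](C)[C@H](C)[C@@H](O)c1cc(OC)c(OC)c(OC)c12
F10 | step 12 | (6R,7S,8R)-6-benzoyloxy silyl dienol ether | CC[Si](CC)(CC)OC1=CCC2(C=C1OC)C[C@@H](C)[C@H](C)[C@@H](OC(=O)c1ccccc1)c1cc(OC)c(OC)c(OC)c12
F11 | step 10 | 4-[(2R,3S)-4-hydroxy-2,3-dimethylbutyl]-4-(2,3,4-trimethoxyphenyl)cyclohex-2-en-1-one | O=C1C=CC(CC1)(C[C@@H](C)[C@H](C)CO)c1ccc(OC)c(OC)c1OC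
F12 | step 10 | (2S,3R)-2,3-dimethyl-4-[4-oxo-1-(2,3,4-trimethoxyphenyl)cyclohex-2-en-1-yl]butanoic acid | O=C1C=CC(CC1)(C[C@@H](C)[C@H](C)C(=O)O)c1ccc(OC)c(OC)c1OC
F13 | step 10 | (7S,8R)-spiro dione without the C3' methoxy group (ring C cyclohex-2'-en-4'-one; C6 ketone) | O=C1C=CC2(CC1)C[C@@H](C)[C@H](C)C(=O)c1cc(OC)c(OC)c(OC)c12
F14 | step 10 | 2',3'-epoxide of F13, mixture of diastereomers | O=C1CCC3(C[C@@H](C)[C@H](C)C(=O)c4cc(OC)c(OC)c(OC)c34)C2OC12
A1 | alternative 1 | achiral benzocycloheptadienone: C6 ketone, C7=C8 double bond, two methyl ester groups on the future Cs | COC(=O)C1(C(=O)OC)CC=CC(=O)c2cc(OC)c(OC)c(OC)c21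
A2 | alternative 1 | trans-7,8-dimethyl benzosuberone gem-diester | COC(=O)C1(C(=O)OC)C[C@@H](C)[C@H](C)C(=O)c2cc(OC)c(OC)c(OC)c21
A3 | alternative 2 | spiro-indanone with ring C as ketal-protected cyclohexanone | O=C1CC2(CCC3(CC2)OCCO3)c2c(OC)c(OC)c(OC)cc21
A4 | alternative 2 | but-2-yne | CC#CC
A5 | alternative 2 | 7,8-dimethyl benzocycloheptenone with tetrasubstituted C7=C8 bond | O=C1C(C)=C(C)CC2(CCC3(CC2)OCCO3)c2c(OC)c(OC)c(OC)cc21
A6 | alternative 3 | achiral aryl aldehyde: formyl group on Ca, malonate carbon (future Cs) bearing a 2-methylbut-2-enyl chain | COC(=O)C(CC(C)=CC)(C(=O)OC)c1c(C=O)cc(OC)c(OC)c1OC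
A7 | alternative 3 | 6,7-cis homoallylic alcohol with exocyclic methylene at C8 | COC(=O)C1(C(=O)OC)CC(=C)[C@H](C)[C@H](O)c2cc(OC)c(OC)c(OC)c21
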